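## Retrosynthetic overview

1. The target comes from an acetonide-fused epoxy enone by acetal cleavage, acetylation of the primary alcohol and desilylation.
2. Key disconnection: the C5–C6 bond (vinylogous aldol) and the O7–C1 bond (displacement of a tertiary chloride) are made together, so one base treatment of an acyclic (S)-α-chloro-α-formyl ketone closes the cyclohexenone and the oxirane at once.
3. The chloride comes from enantioselective chlorination of a 2-alkyl formyl ketone, itself from Tsuji–Trost coupling of a formyl ketone with silyl-protected 12-hydroxyfarnesyl acetate (SeO2 oxidation of farnesyl acetate).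
4. The formyl ketone comes from formylation of the Wittig product of 2,2-dimethyl-1,3-dioxan-5-one and acetonylidenetriphenylphosphorane.
5. Ring order: dioxane (bought, temporary), then cyclohexenone and oxirane together, then the dioxane is removed.

Assumption: locants C1–C6/O7 refer to the 7-oxabicyclo[4.1.0]hept-3-en-2-one core of the target, and the (S,S)-bis(oxazoline) ligand is taken to give the (S)-chloride (its antipode is used if the sense of induction is the reverse).

## Route

Step 1
Reactants: 1 (2E,6E)-farnesyl acetate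
Product: 2 (2E,6E,10E)-12-hydroxyfarnesyl acetate
Conditions: SeO2 (10 mol %), t-BuOOH, salicylic acid (10 mol %), CH2Cl2, rt
Reagents that add atoms: tert-butyl hydroperoxide, CC(C)(C)OO
Why: Catalytic SeO2/t-BuOOH allylic oxidation (Riley type; ene reaction then [2,3]-sigmatropic shift) hydroxylates the (E)-methyl of the terminal, most electron-rich trisubstituted alkene, the 2,3-alkene being deactivated by the allylic acetate, so the 10E allylic alcohol geometry is set by the mechanism.

Step 2
Reactants: 2 (2E,6E,10E)-12-hydroxyfarnesyl acetate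
Product: 3 (2E,6E,10E)-12-(tert-butyldiphenylsilyloxy)farnesyl acetate
Conditions: TBDPSCl, imidazole, CH2Cl2, 0 °C to rt
Reagents that add atoms: tert-butyl(chloro)diphenylsilane, CC(C)(C)[Si](Cl)(c1ccccc1)c1ccccc1
Why: Standard silylation of the primary allylic alcohol; the TBDPS ether survives the Lewis-acid, carbonate and aqueous acetic acid steps and is removed last by fluoride.

Step 3
Reactants: 4 2,2-dimethyl-1,3-dioxan-5-one; 5 1-(triphenylphosphoranylidene)propan-2-one
Product: 6 1-(2,2-dimethyl-1,3-dioxan-5-ylidene)propan-2-one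
Conditions: toluene, 90 °C
Reagents that add atoms: none
Why: Wittig olefination of the electrophilic α,α'-dioxygenated ketone with the stabilised acyl ylide; the ketone is symmetric, so there is no E/Z issue and both dioxane CH2 groups are equivalent γ-positions.

Step 4
Reactants: 6 1-(2,2-dimethyl-1,3-dioxan-5-ylidene)propan-2-one
Product: 8 4-(2,2-dimethyl-1,3-dioxan-5-ylidene)-3-oxobutanal, via lithium enolate 7 (not isolated)
Conditions: LDA, THF, −78 °C; CF3CH2OCHO, −78 °C; then 1 M HCl
Reagents that add atoms: 2,2,2-trifluoroethyl formate, O=COCC(F)(F)F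
Why: Kinetic α'-deprotonation of the methyl ketone followed by Claisen-type formylation of the enolate with the activated formate gives the hydroxymethylene ketone, a soft 1,3-dicarbonyl pronucleophile.

Step 5
Reactants: 8 4-(2,2-dimethyl-1,3-dioxan-5-ylidene)-3-oxobutanal (1.5 equiv); 3 (2E,6E,10E)-12-(tert-butyldiphenylsilyloxy)farnesyl acetate
Product: 9 2-[12-(tert-butyldiphenylsilyloxy)farnesyl]-4-(2,2-dimethyl-1,3-dioxan-5-ylidene)-3-oxobutanal (enolisable C2, not stereodefined)
Conditions: Pd(PPh3)4 (5 mol %), Et3N, THF, 50 °C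
Reagents that add atoms: none
Why: Tsuji–Trost allylic alkylation: zerovalent palladium ionises only the allylic acetate and the soft 1,3-dicarbonyl anion attacks the unsubstituted terminus of the syn π-allyl complex, giving the linear product with the 2E geometry retained, while the excess of 8 suppresses double allylation.

Step 6
Reactants: 9 2-[12-(tert-butyldiphenylsilyloxy)farnesyl]-4-(2,2-dimethyl-1,3-dioxan-5-ylidene)-3-oxobutanal
Product: 10 (2S)-2-chloro-2-[12-(tert-butyldiphenylsilyloxy)farnesyl]-4-(2,2-dimethyl-1,3-dioxan-5-ylidene)-3-oxobutanal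
Conditions: NCS, Cu(OTf)2 (10 mol %), (S,S)-t-Bu-box (11 mol %), Et2O, 0 °C
Reagents that add atoms: N-chlorosuccinimide, O=C1CCC(=O)N1Cl
Why: Proposed new method: enantioselective electrophilic α-chlorination in which the hydroxymethylene enol of 9 binds divalent copper as a planar six-membered chelate and the C2-symmetric bis(oxazoline) shields one enolate face from NCS, setting the quaternary (S)-C–Cl centre; the closest known reaction is the Cu(OTf)2–bis(oxazoline)/NCS chlorination of 2-substituted β-keto esters, extended here to a 2-alkyl β-keto aldehyde, and NCS without protic acid leaves the isolated trisubstituted alkenes untouched.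

Step 7
Reactants: 10 (2S)-2-chloro-2-[12-(tert-butyldiphenylsilyloxy)farnesyl]-4-(2,2-dimethyl-1,3-dioxan-5-ylidene)-3-oxobutanal
Product: 13 acetonide-fused (1R,5R,6R)-epoxy enone, via caesium dienolate 11 (not isolated), via caesium chlorohydrin alkoxide 12 (not isolated)
Conditions: Cs2CO3 (1.0 equiv), 4 Å MS, MeCN, 0 °C to rt
Reagents that add atoms: none
Why: Proposed new method: a vinylogous Darzens-type annulation in which reversible γ-deprotonation at a dioxane CH2 gives dienolate 11, whose γ-carbon adds to the non-enolisable aldehyde (six-membered ring, intramolecular vinylogous aldol) to give alkoxide 12, and only the aldolate with O− anti-periplanar to the axial C–Cl (Cornforth-type arrangement, side chain equatorial) can expel chloride by SN2 with inversion to close the oxirane, the other aldolates reverting; the (S)-C–Cl centre thereby fixes C1 and C6, while the endocyclic enol-ether geometry of the dienolate forces the new C5–O bond pseudo-equatorial and cis to the oxirane, giving the 1R,5R,6R array; the closest known reactions are intramolecular vinylogous aldol cyclisations and the aldol/SN2 closure of γ-chloro-β-keto esters to epoxycyclohexanones.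

Step 8
Reactants: 13 acetonide-fused (1R,5R,6R)-epoxy enone
Product: 14 (1R,5R,6R)-5-hydroxy-4-(hydroxymethyl)-1-[12-(tert-butyldiphenylsilyloxy)farnesyl]-7-oxabicyclo[4.1.0]hept-3-en-2-one
Conditions: AcOH/THF/H2O (3:1:1), 35 °C
Reagents that add atoms: none
Why: Acid-catalysed hydrolysis of the 1,3-dioxane acetal; the electron-poor α,β-epoxy ketone resists acid opening, the TBDPS ether and the trisubstituted alkenes are stable, and no stereocentre is touched.

Step 9
Reactants: 14 (1R,5R,6R)-5-hydroxy-4-(hydroxymethyl)-1-[12-(tert-butyldiphenylsilyloxy)farnesyl]-7-oxabicyclo[4.1.0]hept-3-en-2-one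
Product: 15 [(1R,5R,6R)-5-hydroxy-2-oxo-1-[12-(tert-butyldiphenylsilyloxy)farnesyl]-7-oxabicyclo[4.1.0]hept-3-en-4-yl]methyl acetate
Conditions: AcCl, 2,4,6-collidine, CH2Cl2, −78 °C
Reagents that add atoms: acetyl chloride, CC(Cl)=O
Why: Chemoselective O-acylation: acetyl chloride with the hindered base at −78 °C acetylates the primary allylic alcohol much faster than the secondary alcohol flanked by the oxirane.

Step 10
Reactants: 15 [(1R,5R,6R)-5-hydroxy-2-oxo-1-[12-(tert-butyldiphenylsilyloxy)farnesyl]-7-oxabicyclo[4.1.0]hept-3-en-4-yl]methyl acetate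
Product: 16 target, [(1R,5R,6R)-5-hydroxy-1-[(2E,6E,10E)-12-hydroxy-3,7,11-trimethyldodeca-2,6,10-trien-1-yl]-2-oxo-7-oxabicyclo[4.1.0]hept-3-en-4-yl]methyl acetate
Conditions: HF·pyridine, pyridine, THF, 0 °C to rt
Reagents that add atoms: none
Why: Fluoride-mediated Si–O cleavage under buffered, non-basic conditions removes the TBDPS group without acetate migration or hydrolysis and without base-induced opening of the epoxy enone.

## Compound list

1 | (2E,6E)-3,7,11-trimethyldodeca-2,6,10-trien-1-yl acetate (E,E-farnesyl acetate) | CC(=O)OC/C=C(\C)CC/C=C(\C)CCC=C(C)C | starting material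
2 | (2E,6E,10E)-12-hydroxy-3,7,11-trimethyldodeca-2,6,10-trien-1-yl acetate | CC(=O)OC/C=C(\C)CC/C=C(\C)CC/C=C(\C)CO | intermediate
3 | (2E,6E,10E)-12-[(tert-butyldiphenylsilyl)oxy]-3,7,11-trimethyldodeca-2,6,10-trien-1-yl acetate | CC(=O)OC/C=C(\C)CC/C=C(\C)CC/C=C(\C)CO[Si](c1ccccc1)(c1ccccc1)C(C)(C)C | intermediate
4 | 2,2-dimethyl-1,3-dioxan-5-one | CC1(C)OCC(=O)CO1 | starting material
5 | 1-(triphenylphosphoranylidene)propan-2-one | CC(=O)C=P(c1ccccc1)(c1ccccc1)c1ccccc1 | starting material
6 | 1-(2,2-dimethyl-1,3-dioxan-5-ylidene)propan-2-one | CC(=O)C=C1COC(C)(C)OC1 | intermediate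
7 | lithium 3-(2,2-dimethyl-1,3-dioxan-5-ylidene)prop-1-en-2-olate (kinetic enolate of 6, not isolated) | [Li+].[O-]C(=C)C=C1COC(C)(C)OC1 | intermediate
8 | 4-(2,2-dimethyl-1,3-dioxan-5-ylidene)-3-oxobutanal (present mainly as its hydroxymethylene enol) | O=CCC(=O)C=C1COC(C)(C)OC1 | intermediate
9 | 2-[(2E,6E,10E)-12-(tert-butyldiphenylsilyloxy)-3,7,11-trimethyldodeca-2,6,10-trien-1-yl]-4-(2,2-dimethyl-1,3-dioxan-5-ylidene)-3-oxobutanal (C2 enolisable, not stereodefined) | O=CC(C/C=C(\C)CC/C=C(\C)CC/C=C(\C)CO[Si](c1ccccc1)(c1ccccc1)C(C)(C)C)C(=O)C=C1COC(C)(C)OC1 | intermediate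
10 | (2S)-2-chloro-2-[(2E,6E,10E)-12-(tert-butyldiphenylsilyloxy)-3,7,11-trimethyldodeca-2,6,10-trien-1-yl]-4-(2,2-dimethyl-1,3-dioxan-5-ylidene)-3-oxobutanal | O=C[C@@](Cl)(C/C=C(\C)CC/C=C(\C)CC/C=C(\C)CO[Si](c1ccccc1)(c1ccccc1)C(C)(C)C)C(=O)C=C1COC(C)(C)OC1 | intermediate
11 | caesium dienolate of 10 (γ-deprotonated at a dioxane CH2, C–Cl centre unchanged, not isolated) | [Cs+].O=C[C@@](Cl)(C/C=C(\C)CC/C=C(\C)CC/C=C(\C)CO[Si](c1ccccc1)(c1ccccc1)C(C)(C)C)C([O-])=CC1=COC(C)(C)OC1 | intermediate
12 | caesium alkoxide of the cyclised chlorohydrin (C–Cl and C–O− trans, ring-fusion C–O cis to C–O−, not isolated) | [Cs+].CC1(C)OCC2=CC(=O)[C@](Cl)(C/C=C(\C)CC/C=C(\C)CC/C=C(\C)CO[Si](c3ccccc3)(c3ccccc3)C(C)(C)C)[C@H]([O-])[C@@H]2O1 | intermediate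
13 | isopropylidene acetal (1,3-dioxane bridging O5 and the C4 CH2O) of diol 14; (1R,5R,6R)-epoxy enone core with the silylated side chain at C1 | CC1(C)OCC2=CC(=O)[C@]3(C/C=C(\C)CC/C=C(\C)CC/C=C(\C)CO[Si](c4ccccc4)(c4ccccc4)C(C)(C)C)O[C@@H]3[C@@H]2O1 | intermediate
14 | (1R,5R,6R)-5-hydroxy-4-(hydroxymethyl)-1-[(2E,6E,10E)-12-(tert-butyldiphenylsilyloxy)-3,7,11-trimethyldodeca-2,6,10-trien-1-yl]-7-oxabicyclo[4.1.0]hept-3-en-2-one | OCC1=CC(=O)[C@]2(C/C=C(\C)CC/C=C(\C)CC/C=C(\C)CO[Si](c3ccccc3)(c3ccccc3)C(C)(C)C)O[C@@H]2[C@@H]1O | intermediate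
15 | [(1R,5R,6R)-5-hydroxy-2-oxo-1-[(2E,6E,10E)-12-(tert-butyldiphenylsilyloxy)-3,7,11-trimethyldodeca-2,6,10-trien-1-yl]-7-oxabicyclo[4.1.0]hept-3-en-4-yl]methyl acetate | CC(=O)OCC1=CC(=O)[C@]2(C/C=C(\C)CC/C=C(\C)CC/C=C(\C)CO[Si](c3ccccc3)(c3ccccc3)C(C)(C)C)O[C@@H]2[C@@H]1O | intermediate
16 | [(1R,5R,6R)-5-hydroxy-1-[(2E,6E,10E)-12-hydroxy-3,7,11-trimethyldodeca-2,6,10-trien-1-yl]-2-oxo-7-oxabicyclo[4.1.0]hept-3-en-4-yl]methyl acetate | CC(=O)OCC1=CC(=O)[C@]2(C/C=C(\C)CC/C=C(\C)CC/C=C(\C)CO)O[C@@H]2[C@@H]1O | target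

## Step count and risk

Total steps: 10. Longest linear sequence: 8 steps (steps 1, 2, 5–10 from 1; equally steps 3–10 from 4).

Three steps most likely to fail:

**Step 7 (double ring closure).** The dienolate geometry that can cyclise is the less populated one. Aldehyde 10 can be deformylated by adventitious nucleophiles, and the product can suffer γ-deprotonation with E1cB opening of the oxirane while carbonate is still present. The fallback sets out from 10 and replaces the anionic cascade by a Lewis-acid sequence. TMSOTf and i-Pr2NEt in CH2Cl2 at −78 °C generate the silyl dienol ether in situ and trigger an intramolecular vinylogous Mukaiyama aldol. This gives the isolable cyclised chlorohydrin trimethylsilyl ether F1, relying on the same Cornforth-type facial preference. TBAF in THF at 0 °C then unmasks the alkoxide, which displaces the chloride and rejoins the route at 13.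

**Step 6 (enantioselective chlorination).** A β-keto aldehyde has not been used in this catalysis, so the ee may be low or the Lewis acid may promote deformylation. The fallback sets out from 8 and moves the stereo-defining event to the C–C bond formation. Chlorination of 8 with NCS alone gives the configurationally labile chloro formyl ketone F2. Palladium-catalysed asymmetric allylic alkylation of F2 with 3 (Pd2(dba)3, DACH-phenyl Trost ligand, Et3N, CH2Cl2) then creates the quaternary C–Cl centre and rejoins the route at 10.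

**Step 5 (Tsuji–Trost coupling).** Branched regioisomer, partial loss of the 2E geometry or double allylation are possible. The fallback sets out from 3 and 6 and uses classical enolate alkylation before formylation. Methanolysis of 3 (K2CO3, MeOH) gives allylic alcohol F3, and Appel bromination (CBr4, PPh3, CH2Cl2, 0 °C) gives allylic bromide F4. Lithium enolate 7 (from 6, LDA, THF, −78 °C) is alkylated with F4 to give ketone F5. Kinetic α'-formylation of F5 (LDA, CF3CH2OCHO) rejoins the route at 9.

## Further compounds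

F1 | step 7 | trimethylsilyl ether of the cyclised chlorohydrin (C–Cl and C–OSiMe3 trans, ring-fusion C–O cis to C–OSiMe3) | CC1(C)OCC2=CC(=O)[C@](Cl)(C/C=C(\C)CC/C=C(\C)CC/C=C(\C)CO[Si](c3ccccc3)(c3ccccc3)C(C)(C)C)[C@H](O[Si](C)(C)C)[C@@H]2O1
F2 | step 6 | 2-chloro-4-(2,2-dimethyl-1,3-dioxan-5-ylidene)-3-oxobutanal | O=CC(Cl)C(=O)C=C1COC(C)(C)OC1
F3 | step 5 | (2E,6E,10E)-12-[(tert-butyldiphenylsilyl)oxy]-3,7,11-trimethyldodeca-2,6,10-trien-1-ol | OC/C=C(\C)CC/C=C(\C)CC/C=C(\C)CO[Si](c1ccccc1)(c1ccccc1)C(C)(C)C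
F4 | step 5 | (2E,6E,10E)-1-bromo-12-[(tert-butyldiphenylsilyl)oxy]-3,7,11-trimethyldodeca-2,6,10-triene | BrC/C=C(\C)CC/C=C(\C)CC/C=C(\C)CO[Si](c1ccccc1)(c1ccccc1)C(C)(C)C
F5 | step 5 | (5E,9E,13E)-15-[(tert-butyldiphenylsilyl)oxy]-1-(2,2-dimethyl-1,3-dioxan-5-ylidene)-6,10,14-trimethylpentadeca-5,9,13-trien-2-one | O=C(CC/C=C(\C)CC/C=C(\C)CC/C=C(\C)CO[Si](c1ccccc1)(c1ccccc1)C(C)(C)C)C=C1COC(C)(C)OC1
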